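The constants are those of an exercise; the rest is arithmetic.

**Start here.** Draw the big curve from the J charge first, then reckon G as a small correction to it.

X 0.0050 M; J 4.00 mM; time 10 min

    L ⇌ X.J, rate k1*(cs1 - [X.J]) while solid is left; crystals form when [X.J] > cs1 (cs1 = 0.096 mM, k1 = 11 s⁻¹)
    X + J → X.J (k2 = 13 L mol⁻¹ s⁻¹)
    X.J ⇌ G (K3 = 1.1, k3 = 0.0033 s⁻¹)

- for X.J the L are counted in
- as a solid, counted per litre of solution: L
- the reaction counts as stopped when no species that holds the X changes by six tenths of a point or more over the second half of the time
- run time (flask): 10 min

* at 10 min, what has stopped the reaction, if anything has (forward and back rates have come level / J has run out first / all of X has reacted / it is still moving)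
* share of the X used up at 10 min
* X.J at 10 min, in percent of the X charged
* G at 10 min, in percent of the X charged
* amount of X.J if the flask were left three thousand times as long, in percent of the X charged

**Main curve.** X and J start by making X.J at 0.260 mM s⁻¹, so the solubility 0.096 mM is passed after 0.369 s, well before the half-life of X by that step with J as charged, 0.22 min. From there the new X.J goes into crystals. J is the limiting reagent, so the curve bends towards a level of 80.0% of the X charged. The last J fades with a half-life of 0.889 min, shorter than the 10 min run. The integrated rate law leaves 0.00820% of its charge, so I commit to J running out first.

**Small correction.** With crystals present, dissolved X.J stays near its solubility, since 11 s⁻¹ far exceeds 0.0033 s⁻¹. G is then fed at a steady rate and returns in proportion to itself. It rises towards the crystal ceiling on G, the G level with a saturated solution, in percent of the X charged: 2.11%. Its half-life of approach is 3.85 min, so at 10 min I reckon G at 1.76%. X.J is the level minus G: 78.2% then, and 77.9% in the long run.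

**The forecast.** It gives J has run out first, conversion 80%, X.J 77.9%, G 2.07% and long-run X.J 77.9%, holding that “G can only approach about 0.106 mM”. At the asked time its G is higher than mine.

**The run.** The simulation gives J has run out first, conversion 80.0%, X.J 78.2%, G 1.77% and long-run X.J 77.9%.

**Second flask.** Without the back reaction of G to X.J, G in this flask reaches 3.82% at 10 min instead of 1.77%, above the 2.11% ceiling. With that back reaction, G in this flask reads 2.11% at 100 min. In the neighbour charged with 0.013 M of X, the ceiling drops to 0.812%, and the same climb gives 0.678% at 10 min; that neighbour reads G 0.679%.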